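At most 28.1% of the charge can enter solution in 1.5 min, so a target yield above that is impossible in this flask.

solid substrate 5.0 × 10⁻⁴ M; free catalyst 2.5 mol%; time 1.5 min

    starting material + free catalyst ⇌ catalyst intermediate (K1 = 74000 M⁻¹, k1 = 5500 M⁻¹ s⁻¹)
    catalyst intermediate → free catalyst + target (k2 = 2.4 s⁻¹)
    solid substrate ⇌ starting material, rate k3*(cs3 - [starting material]) while solid is left; crystals form when [starting material] > cs3 (cs3 = 0.052 mM, k3 = 0.030 s⁻¹)
    free catalyst + target → free catalyst + over-reaction product (k4 = 5200 M⁻¹ s⁻¹)
    catalyst intermediate + target → spent catalyst (k5 = 90 M⁻¹ s⁻¹)

- percent here means solid substrate units held: one spent catalyst counts as two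
- solid substrate is a solid; its amount is given per volume of the solution
- at the start none of the solid substrate is in solution
- starting material means what is dissolved; the solid is not counted in it
- run time (flask): 1.5 min

- how much target there is at 1.5 min, in percent of the solid substrate charged
- concentration of starting material in solution at 1.5 min, in percent of saturation

- The equilibrium constant can be rough, because the way back from catalyst intermediate, 0.0743 s⁻¹, is much slower than its way forward, 2.4 s⁻¹.
- The constant for spent catalyst can be rough too: even with the whole charge as target, that loss runs at 0.0450 s⁻¹ per intermediate, much slower than 2.4 s⁻¹.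
- The rate constant of step 2, 2.4 s⁻¹, needs no precision either. Capture at saturation, 0.286 s⁻¹, is slower, so I reckon [catalyst intermediate] below 11.9% of [free catalyst], and I take [free catalyst] as 1.25 × 10⁻⁵ M.
- The numbers that matter are the solubility, the dissolution coefficient, capture at 0.0688 s⁻¹ and the pseudo-first-order burn of target at 0.0650 s⁻¹. My answer scales directly with solubility and inversely with the burn constant.
- The burn time, 15.4 s, is shorter than 1.5 min, so I reckon a steady level.
- Dissolution and capture balance at [starting material] = 1.58 × 10⁻⁵ M, or 30.4% of saturation, with inflow 1.09 × 10⁻⁶ M s⁻¹.
- So I reckon target at 3.34%: this is the target plateau, the inflow divided by the burn and by the charge.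
- The forecast gives 3.4% and 32%, holding that “Dissolution is the bottleneck”; both my figures are lower than its.
- This flask gives 3.36% and 31.9%. Its target still reads 3.41% at 3.00 min. With half the dissolution coefficient, the plateau reckons 1.97%, and that run gives 1.97%.
- For the neighbour with 2.0 × 10⁻⁴ M of solid substrate at the same loading, the plateau gives 14.3%. That neighbour reaches 11.7% at 1.5 min, below its plateau.

The constants were set for the occasion.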